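**Plan**

- Retrosynthesis: the five O–CH3 bonds are cut first, then water is added back across C2=C3 of both rings C. Next both C3–C4 bonds are cut, then both O1–C2 ether bonds (phenoxide plus α-bromoketone), and last the diaryl ether C–O bond and the ring A C–CHO and C–Cl bonds.
- Enabling feature: in each ring C, C4 (on ring A) and C3 (bearing ring B) both derive from carbonyl carbons, a ring A aldehyde and a ring B aryl ketone held together by the O1–C2 phenacyl ether. The C3–C4 bond therefore joins two electrophilic carbons and calls for polarity reversal of the aldehyde.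
- Forward: the diaryl ether core is made from two acetophenones and brominated twice. Ring A is prepared as a 3-chlorosalicylaldehyde and two ether bonds are formed. Both rings C then close in one carbene-catalysed operation, dehydration gives both chromones, and demethylation comes last.
- Stereochemistry: the target is achiral. The two C3 carbinol centres of the key step form without control and are erased by the dehydration. The 8-chloro pattern is fixed by placing the ether oxygen next to chlorine before ring closure.

Key step: step 6

**Route**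

Step 1
Reactants: 1 3'-hydroxy-4'-methoxyacetophenone; 2 4'-fluoroacetophenone
Product: 3 1-[3-(4-acetylphenoxy)-4-methoxyphenyl]ethan-1-one
Conditions: K2CO3, DMF, 120 °C
Reagents that add atoms: none
Why: Nucleophilic aromatic substitution (SNAr), in which the para-acetyl group activates the C–F bond of 2 toward the potassium phenoxide of 1, the standard entry to 4-acylphenyl aryl ethers.

Step 2
Reactants: 3 1-[3-(4-acetylphenoxy)-4-methoxyphenyl]ethan-1-one
Product: 4 2-bromo-1-{4-[5-(bromoacetyl)-2-methoxyphenoxy]phenyl}ethan-1-one
Conditions: CuBr2 (4.2 equiv), EtOAc/CHCl3 (1:1), reflux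
Reagents that add atoms: CuBr2, SMILES [Cu+2].[Br-].[Br-]
Why: α-Bromination of aryl methyl ketones with CuBr2 proceeds through the enol, should stop at the monobromide on each acetyl group, and is mild enough to leave the alkoxy-substituted ring unbrominated.

Step 3
Reactants: 5 3,5-dimethoxyphenol
Product: 6 2-chloro-3,5-dimethoxyphenol
Conditions: SO2Cl2 (1.0 equiv), CHCl3, 0 °C to rt
Reagents that add atoms: sulfuryl chloride, SMILES O=S(=O)(Cl)Cl
Why: Electrophilic aromatic chlorination ortho to the hydroxyl group, where the two ortho carbons are equivalent; the symmetrical 4-chloro isomer and dichlorinated material are the expected minor products and should be removable by chromatography.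

Step 4
Reactants: 6 2-chloro-3,5-dimethoxyphenol
Product: 7 3-chloro-2-hydroxy-4,6-dimethoxybenzaldehyde
Conditions: MgCl2, Et3N, (CH2O)n, MeCN, reflux; then aq. HCl
Reagents that add atoms: paraformaldehyde (reacts as formaldehyde), SMILES C=O
Why: Magnesium-mediated ortho-formylation of a phenol (Casnati–Skattebøl reaction) delivers formaldehyde only to a carbon ortho to the phenoxide, and since one ortho carbon carries chlorine the formyl group can only enter the other, which places chlorine next to the phenol oxygen without ambiguity.

Step 5
Reactants: 4 2-bromo-1-{4-[5-(bromoacetyl)-2-methoxyphenoxy]phenyl}ethan-1-one; 7 3-chloro-2-hydroxy-4,6-dimethoxybenzaldehyde (2.2 equiv)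
Product: 8 3-chloro-2-(2-{4-[5-(2-(2-chloro-6-formyl-3,5-dimethoxyphenoxy)acetyl)-2-methoxyphenoxy]phenyl}-2-oxoethoxy)-4,6-dimethoxybenzaldehyde (the bis(2-formylaryl phenacyl ether))
Conditions: K2CO3, DMF, 0 °C to rt
Reagents that add atoms: none
Why: Twofold Williamson ether synthesis (SN2) of the acidic phenoxide of 7 on the very reactive primary α-bromoketone carbons, run cold with a carbonate base so that aldol condensation of the product to a 2-aroylbenzofuran (Rap–Stoermer reaction) stays slow.

Step 6
Reactants: 8 the bis(2-formylaryl phenacyl ether)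
Product: 9 8-chloro-3-{4-[5-(8-chloro-3-hydroxy-5,7-dimethoxy-4-oxochroman-3-yl)-2-methoxyphenoxy]phenyl}-3-hydroxy-5,7-dimethoxychroman-4-one (mixture of diastereomers at the two C3 carbinol carbons)
Conditions: 2-(pentafluorophenyl)-6,7-dihydro-5H-pyrrolo[2,1-c][1,2,4]triazol-2-ium tetrafluoroborate (20 mol%), Et3N (40 mol%), toluene (0.02 M), rt to 40 °C, Ar
Reagents that add atoms: none
Why: This is a twofold intramolecular crossed aldehyde–ketone benzoin reaction under N-heterocyclic carbene catalysis, the known route to 3-hydroxychroman-4-ones: the triazolylidene freed by Et3N adds to each formyl group, proton transfer gives the nucleophilic enaminol (Breslow intermediate, an acyl anion equivalent), its carbon (future C4) adds to the tethered aryl ketone carbon (future C3), and loss of the carbene releases the α-hydroxy ketone. Each ring C closes in a 6-exo-trig mode. The two new carbinol centres are not controlled, because the catalyst is achiral and the second unit is remote, so 9 should form as a diastereomer mixture, which is harmless since step 7 removes both centres. The step needs chemoselectivity for the crossed product over intermolecular aldehyde–aldehyde benzoin and over base-induced aldol closure to a 2-aroylbenzofuran; the first is secured by the six-membered intramolecular transition state, the dilution and the two ortho substituents flanking each formyl group, the second by the weak amine base, which should not enolise the α-aryloxy ketone appreciably. Only the aldehyde carbon can become the donor, and the ether oxygen already sits on the carbon next to chlorine, so only the 8-chloro ring fusion can result.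

Step 7
Reactants: 9 the bis(3-hydroxychroman-4-one)
Product: 10 8-chloro-3-{4-[5-(8-chloro-5,7-dimethoxy-4-oxo-4H-chromen-3-yl)-2-methoxyphenoxy]phenyl}-5,7-dimethoxy-4H-chromen-4-one
Conditions: Burgess reagent (methyl N-(triethylammoniosulfonyl)carbamate, 3 equiv), toluene, 70 °C
Reagents that add atoms: none
Why: Dehydration of a tertiary alcohol through its sulfamate ester (syn elimination) can only use the hydrogens on C2, so it gives the C2=C3 bond of each chromone, driven by conjugation with the ring oxygen and the carbonyl group, and removes both stereocentres.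

Step 8
Reactants: 10 the pentamethyl ether bis-chromone
Product: 11 Bisoflavolin M, 8-chloro-3-{4-[5-(8-chloro-5,7-dihydroxy-4-oxo-4H-chromen-3-yl)-2-hydroxyphenoxy]phenyl}-5,7-dihydroxy-4H-chromen-4-one
Conditions: BBr3 (15 equiv), CH2Cl2, −78 °C to rt; then MeOH, H2O
Reagents that add atoms: none
Why: Lewis acid cleavage of aryl methyl ethers by BBr3 (bromide attacks the methyl group of the boron-complexed ether) spares the diaryl ether, the aryl chlorides and the chromone rings, and the cold anhydrous conditions avoid the pyranone ring opening that would allow Wessely–Moser isomerisation of the 8-chloro to the 6-chloro pattern.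

**Compound list**

1 | 3'-hydroxy-4'-methoxyacetophenone | CC(=O)c1ccc(OC)c(O)c1 | starting material
2 | 4'-fluoroacetophenone | CC(=O)c1ccc(F)cc1 | starting material
3 | 1-[3-(4-acetylphenoxy)-4-methoxyphenyl]ethan-1-one | CC(=O)c1ccc(Oc2cc(C(C)=O)ccc2OC)cc1 | intermediate
4 | 2-bromo-1-{4-[5-(bromoacetyl)-2-methoxyphenoxy]phenyl}ethan-1-one | O=C(CBr)c1ccc(Oc2cc(C(=O)CBr)ccc2OC)cc1 | intermediate
5 | 3,5-dimethoxyphenol | COc1cc(O)cc(OC)c1 | starting material
6 | 2-chloro-3,5-dimethoxyphenol | COc1cc(O)c(Cl)c(OC)c1 | intermediate
7 | 3-chloro-2-hydroxy-4,6-dimethoxybenzaldehyde | O=Cc1c(O)c(Cl)c(OC)cc1OC | intermediate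
8 | 3-chloro-2-(2-{4-[5-(2-(2-chloro-6-formyl-3,5-dimethoxyphenoxy)acetyl)-2-methoxyphenoxy]phenyl}-2-oxoethoxy)-4,6-dimethoxybenzaldehyde | O=Cc1c(OCC(=O)c2ccc(Oc3cc(C(=O)COc4c(Cl)c(OC)cc(OC)c4C=O)ccc3OC)cc2)c(Cl)c(OC)cc1OC | intermediate
9 | 8-chloro-3-{4-[5-(8-chloro-3-hydroxy-5,7-dimethoxy-4-oxochroman-3-yl)-2-methoxyphenoxy]phenyl}-3-hydroxy-5,7-dimethoxychroman-4-one (diastereomer mixture) | O=C1c2c(OC)cc(OC)c(Cl)c2OCC1(O)c1ccc(Oc2cc(C3(O)COc4c(Cl)c(OC)cc(OC)c4C3=O)ccc2OC)cc1 | intermediate
10 | 8-chloro-3-{4-[5-(8-chloro-5,7-dimethoxy-4-oxo-4H-chromen-3-yl)-2-methoxyphenoxy]phenyl}-5,7-dimethoxy-4H-chromen-4-one | O=c1c(-c2ccc(Oc3cc(-c4coc5c(Cl)c(OC)cc(OC)c5c4=O)ccc3OC)cc2)coc2c(Cl)c(OC)cc(OC)c12 | intermediate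
11 | Bisoflavolin M | O=c1c(-c2ccc(Oc3cc(-c4coc5c(Cl)c(O)cc(O)c5c4=O)ccc3O)cc2)coc2c(Cl)c(O)cc(O)c12 | target

**Step count**

Total steps: 8. Longest linear sequence: 6 steps (steps 1, 2, 5, 6, 7, 8; the branch through steps 3 and 4 is equally long).

**Steps most likely to fail**

1. Step 6. Carbene addition to the crowded, electron-rich formyl groups may be slow, so that base-induced aldol closure and dehydration of the phenacyl ether, or a stalled second cyclisation, takes over. The fallback gives up the umpolung and builds ring C by the deoxybenzoin route, setting out from diketone 3 and phenol 6. Willgerodt–Kindler reaction of 3 (S8, morpholine, 130 °C) gives the bis(thiomorpholide) F1. Hydrolysis (NaOH, aq. EtOH, reflux; then HCl) gives the bis(arylacetic acid) F2. Friedel–Crafts acylation of two equivalents of 6 with F2 in BF3·OEt2 at 85 °C, at the only free carbon ortho to the hydroxyl group, gives the bis(2-hydroxydeoxybenzoin) F3. Condensation of F3 with N,N-dimethylformamide dimethyl acetal (DMF, 90 °C) supplies C2 and closes both pyranones, and the route is rejoined at bis-chromone 10.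

2. Step 5. The carbonate base may trigger aldol condensation of the first-formed keto-aldehyde arm to a 2-aroylbenzofuran before the hindered, chelated second phenoxide has reacted. The fallback forms the ether bonds by redox condensation without a base, setting out from 4. Displacement with HCO2Na in aq. EtOH at reflux, with hydrolysis of the formate in the same pot, gives 2-hydroxy-1-{4-[5-(hydroxyacetyl)-2-methoxyphenoxy]phenyl}ethan-1-one F4. Mitsunobu reaction of F4 with two equivalents of 7 (PPh3, diisopropyl azodicarboxylate, THF, 0 °C to rt) returns to the route at 8.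

3. Step 3. Site selection between the ortho and para carbons may be poor, or chlorination may run on to the dichloride, leaving a mixture that is hard to separate. The fallback selects the site by coordination instead of electrophilic preference, setting out from 5. Protection (MOMCl, i-Pr2NEt, CH2Cl2) gives 1,3-dimethoxy-5-(methoxymethoxy)benzene F5. Directed ortho-lithiation (n-BuLi, THF, 0 °C) at the carbon between the acetal oxygen and a methoxy group, then C2Cl6 at −78 °C, gives 2-chloro-1,5-dimethoxy-3-(methoxymethoxy)benzene F6. HCl in MeOH removes the acetal and returns to the route at 6.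

**Further compounds**

F1 | step 6 | 2-(4-{2-methoxy-5-[2-(morpholin-4-yl)-2-sulfanylideneethyl]phenoxy}phenyl)-1-(morpholin-4-yl)ethane-1-thione | S=C(Cc1ccc(Oc2cc(CC(=S)N3CCOCC3)ccc2OC)cc1)N1CCOCC1
F2 | step 6 | 2-{4-[5-(carboxymethyl)-2-methoxyphenoxy]phenyl}acetic acid | OC(=O)Cc1ccc(Oc2cc(CC(=O)O)ccc2OC)cc1
F3 | step 6 | 1-(3-chloro-2-hydroxy-4,6-dimethoxyphenyl)-2-(4-{5-[2-(3-chloro-2-hydroxy-4,6-dimethoxyphenyl)-2-oxoethyl]-2-methoxyphenoxy}phenyl)ethan-1-one | O=C(Cc1ccc(Oc2cc(CC(=O)c3c(O)c(Cl)c(OC)cc3OC)ccc2OC)cc1)c1c(O)c(Cl)c(OC)cc1OC
F4 | step 5 | 2-hydroxy-1-{4-[5-(hydroxyacetyl)-2-methoxyphenoxy]phenyl}ethan-1-one | O=C(CO)c1ccc(Oc2cc(C(=O)CO)ccc2OC)cc1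
F5 | step 3 | 1,3-dimethoxy-5-(methoxymethoxy)benzene | COCOc1cc(OC)cc(OC)c1
F6 | step 3 | 2-chloro-1,5-dimethoxy-3-(methoxymethoxy)benzene | COCOc1cc(OC)cc(OC)c1Cl
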